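## Structural features

The target is a himachalane: a cyclohexene (ring A, C1–C6) cis-fused through C1 and C6 to a cycloheptane (ring B, C1, C6, C7–C11). Ring A carries the C2=C3 alkene with a methyl group on C3 and, on the allylic carbon C4, an ester of 3-hydroxy-4-methoxybenzoic acid. Ring B carries the quaternary gem-dimethyl carbon C11 next to C1 and a tertiary methyl carbinol C7 next to C6. There are four stereocentres, (1S,4R,6R,7S): C1, C6 and C7 are contiguous and C4 lies one methylene (C5) from C6. H1, H6, the C7 methyl group and the C4 oxygen share one face; the C7 hydroxyl is on the other. The fragile groups are the allylic ester (ionisation, allylic transposition, elimination, acyl loss under base), the free phenol and the tertiary alcohol. The skeleton is not the hard part; the difficulty is the relative configuration along C1–C6–C7 beside the quaternary C11, its transfer to C4, and a late inverting esterification. The key step exploits the fact that ring A, read as an arene, is 2-methylanisole (C4–O as methoxy, C3–CH3 as methyl, C1 para and C6 meta to oxygen). C1–C11 is then an aryl–tert-alkyl bond and C6–C7 an aryl–acyl bond, and C7–C11 with its two methyl groups is 5-methylhex-4-enoic acid.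

## Logic of the disconnections

24 ⇒ 23. Only the phenolic O–Si bond is cut. The phenol has to be masked while the ester is made, because a free phenol is a competing nucleophile. The forward step must remove silicon without touching the allylic ester, so the fluoride is buffered.

23 ⇒ 19 + 22. The C4–O ester bond is cut, with inversion at C4 planned. Hydride reduction of the C4 ketone is expected to give the C4 epimer of what is needed, so the acid is brought in as the nucleophile. This splits the molecule into the terpenoid core and the aryl acid. The forward step needs clean displacement at C4 without attack at C2; the tertiary C7 hydroxyl can stay free.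

22 ⇒ 20. The aryl O–Si bond is cut; the forward step must silylate the phenol and leave the acid free.

19 ⇒ 18. The C4–H bond is cut, removing one stereocentre. The forward step needs 1,2-reduction from the face of H6.

18 ⇒ 15. The C2=C3 unsaturation is removed. This gives a saturated ketone that an anisole can supply. The forward step needs enolisation toward the methyl-bearing C3 and not toward C5.

15 ⇒ 13. The C7–CH3 bond is cut and C4 is masked as a ketal. C7 loses its stereocentre and is to be rebuilt under control of the ring fusion. The forward step needs methyl delivery syn to H6 without epimerising C6, and the ketal keeps the nucleophile away from C4.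

13 ⇒ 12 ⇒ 11. C7 is taken back to a secondary carbinol, then the C1–H and C6–H bonds are cut, removing two stereocentres. A tertiary C7 silyl ether could steer hydrogen only by bulk, and the target needs H6 anti to the C7 oxygen. Therefore C7 is kept secondary with its hydroxyl on the face where H1 and H6 must go, so that the hydroxyl can deliver hydrogen to the hindered tetrasubstituted alkene. The price is one oxidation; the later methyl addition replaces an enantioselective methylation.

11 ⇒ 9. The C2–H and C5–H bonds and the ketal C–O bonds are cut, so ring A becomes aromatic and all ring-A stereochemistry disappears. The forward step needs the benzylic C7–O bond to survive dissolving metal, and the alkene must stay at C1=C6.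

9 ⇒ 8. The C7–H bond is cut. This is the only stereocentre set by an external chiral agent; everything else is relayed from it.

8 ⇒ 5 + 6. The C1–C11 and C6–C7 bonds are cut, giving two achiral commercial-grade fragments. The forward step needs alkylation before acylation, alkylation para to methoxy, and acylation at C6. One correction to the usual shorthand: two ring positions flank the new quaternary carbon (C2 and C6), so closure at C6 is a selectivity, not a necessity. C6 wins because it is para to the ring methyl and unflanked, while C2 sits between the methyl group and the quaternary carbon.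

5 ⇒ 4 ⇒ 1 + 2. The C8–C9 bond (α,β bond of the acid) and the ester C–O bond are cut. A [3,3] shift of the tertiary allylic alcohol gives the trisubstituted alkene directly and needs only heat and removal of ethanol.

## Other disconnections considered

Alternative 1: The cut is in ring B at C6–C7 and C10–C11. In the forward sense the oxyallyl cation released from A1 by Et3N in CF3CH2OH would add across the two α-carbons of A2 in a (4+3) cycloaddition to give the oxygen-bridged cycloheptenone A3.
- In favour: one step from two simple liquids makes the whole seven-membered ring and both congested carbons, and C7 arrives with its methyl group and oxygen in place. On this point it is better than the chosen plan, which needs a reduction, an oxidation and a methyl addition at C7. As a key event it is equal (two C–C bonds, one ring).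
- Against: A3 forms as a racemate and no dependable enantioselective version exists for so simple a pair, so a resolution would be needed. The orientation of the unsymmetrical cation toward the methylated furan carbon is not assured. Ring A must be built on the ketone carbon C1 and the methylene C6 with a methyl/oxygen/alkene pattern that a Robinson-type annulation delivers transposed. The ether bridge must be opened at C10–O while C7–O is kept, yet A3 is a β-alkoxy ketone in which base breaks C7–O. The ring-fusion hydrogens still have to be set relative to C7.
- Comparison: it fits ring B better and ring A worse. Mechanistically it is a cation process of comparable reliability. In step economy it falls behind, because everything the arene supplies in the chosen plan (four ring-A carbons, the C3 methyl, the C4 oxygen) must be added afterwards.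

Alternative 2: The cut is at C1–C6 and C4–C5, opening both rings. In the forward sense the triene A4 would undergo an intramolecular Diels–Alder reaction (silyloxy methyl diene onto the tethered vinyl ketone) under a chiral oxazaborolidinium Lewis acid to give A5.
- In favour: both rings, the C2=C3 alkene with its methyl group, and three stereocentres (C1, C6, C4) appear in one step with cis fusion from the endo transition state and no redox detour through an arene. In stereochemical directness and oxidation-state economy on ring A it is better than the chosen plan. Its finish (methyl addition to the C7 ketone from the convex face, inversion at C4) is equal to steps 8 and 12 here.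
- Against: A4 is a sensitive triene (polymerisable vinyl ketone, hydrolysable silyl dienol ether, two alkene geometries to control) that would take roughly eight to ten steps. A five-atom tether closing a seven-membered ring is slow, and the diene terminus carries the quaternary C11. The dienol ether may not survive the Lewis acid, and enantioface control with the carbonyl inside the tether is not assured.
- Comparison: overall length is similar. This alternative concentrates its risk in one demanding step; the chosen plan makes the skeleton in three steps and spreads the risk over a stereochemical relay.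

Alternative 3: The cut is at the ester C4–O bond together with a ring contraction that takes C3 out of ring A (a chloro(methyl)cyclopropane on a cyclopentane). In the forward sense AgBF4 would abstract the endo chloride of A6, the C2–C4 bond would open in the disrotatory sense to the 2-methylcyclohexenyl cation, and acid 22 would capture C4 to give A7.
- In favour: ester, alkene and C3 methyl appear in one late, non-basic, convergent step, and capture on the convex face would give the C4 configuration without an inversion. In its last stage it is better than the chosen plan (one step in place of dehydrogenation, reduction and inverting esterification).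
- Against: the site of capture (C4 or C2) and its face rest on sterics alone. A carboxylic acid is a weak nucleophile, so proton loss to a diene competes. A6 needs a cis-fused hydroazulene with C1, C6 and C7 already set and a face- and endo-selective carbene addition.
- Comparison: the stereochemical problem solved in steps 4–8 here is not removed but moved into a less accessible five–seven ring system. The mechanism is orbital-symmetry controlled only up to the cation, and the total step count would be higher.

Key step: step 3

Remark: atom numbers C1–C11 are the himachalane numbers defined above; compounds 11–15 are carried as both epimers at the methyl-bearing carbon C3, which becomes sp2 again in step 9.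

## Route

Step 1
Reactants: 1 2-methylbut-3-en-2-ol; 2 triethyl orthoacetate
Product: 4 ethyl 5-methylhex-4-enoate, via mixed ketene acetal 3 (not isolated)
Conditions: EtCO2H (cat.), 140 °C, EtOH distilled off
Reagents that add atoms: none
Why: Johnson–Claisen rearrangement: acid-catalysed exchange gives ketene acetal 3, whose [3,3]-sigmatropic shift forms the C8–C9 bond and leaves the trisubstituted alkene; distilling ethanol drives the exchange.

Step 2
Reactants: 4 ethyl 5-methylhex-4-enoate
Product: 5 5-methylhex-4-enoic acid
Conditions: LiOH, THF–H2O, rt; then 1 M HCl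
Reagents that add atoms: lithium hydroxide [Li+].[OH-]
Why: Ester saponification followed by acidification; the isolated alkene is inert to aqueous base.

Step 3
Reactants: 5 5-methylhex-4-enoic acid; 6 2-methylanisole
Product: 8 3-methoxy-2,9,9-trimethyl-6,7,8,9-tetrahydro-5H-benzo[7]annulen-5-one, via aryl hexanoic acid 7 (not isolated)
Conditions: 6 (3 equiv), MeSO3H, 0 °C → rt; then P2O5 (1:10 w/w in MeSO3H), 50 °C
Reagents that add atoms: none
Why: The acid protonates the trisubstituted alkene of 5 to the tertiary C11 cation, which alkylates 6 para to methoxy (C1–C11) to give 7 while the carboxyl group is still unactivated; P2O5 then turns the acid into a mixed anhydride or acylium ion that acylates the ring at C6 (C6–C7). The closest known reaction type is the tandem Friedel–Crafts cycloalkylation–acylation of activated arenes with unsaturated acids or their lactones, which gives tetralones and benzosuberones. Ring B closes in the second event as a seven-membered ring by intramolecular acylation ortho to the tether, with the aromatic C1–C6 bond inside the new ring (a 7-endo-type closure helped by the gem-dimethyl group). No stereocentre is formed. Three selectivities are needed: alkylation before acylation, secured by the staging because cation formation needs no dehydrating agent whereas acylium formation does; para alkylation, secured by the methoxy group and the bulk of the tertiary cation; and acylation at C6 and not C2, secured because C6 is para to the ring methyl and unflanked whereas C2 lies between the methyl group and the new quaternary carbon. The excess of 6 limits double alkylation.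

Step 4
Reactants: 8 3-methoxy-2,9,9-trimethyl-6,7,8,9-tetrahydro-5H-benzo[7]annulen-5-one
Product: 9 (5R)-3-methoxy-2,9,9-trimethyl-6,7,8,9-tetrahydro-5H-benzo[7]annulen-5-ol
Conditions: RuCl(p-cymene)[(R,R)-TsDPEN] (1 mol%), HCO2H–Et3N (5:2), 40 °C
Reagents that add atoms: none
Why: Asymmetric transfer hydrogenation of an aryl ketone: the ruthenium hydride distinguishes the aryl flank from the methylene flank, and by analogy with 1-tetralone the (R,R)-ligand should give the (R)-carbinol, which places the hydroxyl on the face where H1 and H6 are needed; formic acid makes the reduction irreversible.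

Step 5
Reactants: 9 (5R)-3-methoxy-2,9,9-trimethyl-6,7,8,9-tetrahydro-5H-benzo[7]annulen-5-ol
Product: 11 (5'R)-2',9',9'-trimethyl-1',2',4',5',6',7',8',9'-octahydrospiro[1,3-dioxolane-2,3'-benzo[7]annulen]-5'-ol (both C2' epimers), via Birch enol ether 10 (not isolated)
Conditions: n-BuLi, THF, −78 °C; Li, NH3(l), t-BuOH, −78 → −33 °C; isoprene, then NH4Cl; HOCH2CH2OH, PPTS (cat.), CH2Cl2, rt
Reagents that add atoms: ethane-1,2-diol OCCO
Why: Birch reduction adds hydrogen at the two unsubstituted, para-related carbons C2 and C5, leaving the C3=C4 enol ether and the tetrasubstituted C1=C6 alkene. The preformed lithium alkoxide resists benzylic C–O cleavage because t-BuOH is too weak an acid to protonate it and excess lithium is destroyed with isoprene before the quench. Acid-catalysed exchange of the enol ether with the diol then gives the ketal without moving the alkene into conjugation; C3 is protonated unselectively.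

Step 6
Reactants: 11 (5'R)-2',9',9'-trimethyl-1',2',4',5',6',7',8',9'-octahydrospiro[1,3-dioxolane-2,3'-benzo[7]annulen]-5'-ol (both C2' epimers)
Product: 12 (4a'R,5'R,9a'S)-2',9',9'-trimethyldecahydrospiro[1,3-dioxolane-2,3'-benzo[7]annulen]-5'-ol (both C2' epimers)
Conditions: [Ir(cod)(PCy3)(py)]PF6 (10 mol%), H2 (10 bar), CH2Cl2, rt
Reagents that add atoms: none
Why: Hydroxyl-directed hydrogenation: the cationic iridium centre binds the C7 hydroxyl and the alkene together and transfers both hydrogens to the face on the hydroxyl side, a reaction type established for tetrasubstituted ring-fusion alkenes that resist heterogeneous catalysts. Syn addition makes the fusion cis, and delivery from the hydroxyl face fixes C1 (S) and C6 (R).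

Step 7
Reactants: 12 (4a'R,5'R,9a'S)-2',9',9'-trimethyldecahydrospiro[1,3-dioxolane-2,3'-benzo[7]annulen]-5'-ol (both C2' epimers)
Product: 13 (4a'R,9a'S)-2',9',9'-trimethyloctahydrospiro[1,3-dioxolane-2,3'-benzo[7]annulen]-5'(1'H)-one (both C2' epimers)
Conditions: n-Pr4N[RuO4] (5 mol%), NMO, 4 Å MS, CH2Cl2, rt
Reagents that add atoms: none
Why: Perruthenate-catalysed oxidation of a secondary alcohol (Ley–Griffith oxidation) under neutral conditions, chosen so that neither the ketal nor the now enolisable ring-fusion centre C6 is disturbed.

Step 8
Reactants: 13 (4a'R,9a'S)-2',9',9'-trimethyloctahydrospiro[1,3-dioxolane-2,3'-benzo[7]annulen]-5'(1'H)-one (both C2' epimers)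
Product: 15 (4aR,5S,9aS)-5-hydroxy-2,5,9,9-tetramethyldecahydro-3H-benzo[7]annulen-3-one (both C2 epimers), via ketal carbinol 14 (not isolated)
Conditions: MeLi, CeCl3, THF, −78 °C; then 1 M HCl (aq), rt
Reagents that add atoms: methyllithium [Li]C; water O
Why: Organocerium 1,2-addition: the weakly basic methylcerium reagent adds to the enolisable ketone without epimerising C6 and should attack C7 on the convex face, anti to the C5 methylene on the neighbouring ring-fusion carbon, which puts methyl syn to H6 and hydroxyl anti (7S). Aqueous acid in the work-up hydrolyses the dioxolane; the tertiary alcohol is not allylic and should tolerate it.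

Step 9
Reactants: 15 (4aR,5S,9aS)-5-hydroxy-2,5,9,9-tetramethyldecahydro-3H-benzo[7]annulen-3-one (both C2 epimers)
Product: 18 (4aR,5S,9aS)-5-hydroxy-2,5,9,9-tetramethyl-4,4a,5,6,7,8,9,9a-octahydro-3H-benzo[7]annulen-3-one, via bis(trimethylsilyl) enol ether 16 (not isolated), via silyl ether enone 17 (not isolated)
Conditions: TMSCl, NaI, Et3N, MeCN, rt; Pd(OAc)2 (10 mol%), O2 (1 atm), DMSO, rt; then 1 M HCl (aq), THF, 0 °C
Reagents that add atoms: none
Why: Saegusa–Ito dehydrogenation: equilibrating silylation with iodotrimethylsilane made in situ gives the more substituted C3=C4 enol ether and caps the tertiary alcohol; Pd(OAc)2 then forms the enone by palladation at C3 and β-hydride loss from C2, and dilute acid frees the tertiary alcohol. Both C3 epimers converge here.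

Step 10
Reactants: 18 (4aR,5S,9aS)-5-hydroxy-2,5,9,9-tetramethyl-4,4a,5,6,7,8,9,9a-octahydro-3H-benzo[7]annulen-3-one
Product: 19 (3S,4aR,5S,9aS)-2,5,9,9-tetramethyl-4,4a,5,6,7,8,9,9a-octahydro-3H-benzo[7]annulene-3,5-diol
Conditions: NaBH4, CeCl3·7H2O, MeOH, −40 °C
Reagents that add atoms: none
Why: Luche reduction: cerium-activated borohydride reduces the enone carbonyl in the 1,2 sense, and hydride should enter on the face of H6, away from the ring-B carbon on C6 (the cis-carveol-type outcome of 2-methylcyclohexenones). This gives the (4S) alcohol with oxygen anti to H6, the C4 epimer of what the target needs.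

Step 11
Reactants: 20 3-hydroxy-4-methoxybenzoic acid (isovanillic acid)
Product: 22 3-[(tert-butyldimethylsilyl)oxy]-4-methoxybenzoic acid, via silyl ester silyl ether 21 (not isolated)
Conditions: TBSCl (2.3 equiv), imidazole, DMF, rt; then AcOH–THF–H2O, rt
Reagents that add atoms: tert-butyldimethylsilyl chloride CC(C)(C)[Si](C)(C)Cl
Why: Silylation of both acidic hydroxyls, then selective hydrolysis of the much more labile silyl ester, leaves the phenol protected and the carboxylic acid free.

Step 12
Reactants: 19 (3S,4aR,5S,9aS)-2,5,9,9-tetramethyl-4,4a,5,6,7,8,9,9a-octahydro-3H-benzo[7]annulene-3,5-diol; 22 3-[(tert-butyldimethylsilyl)oxy]-4-methoxybenzoic acid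
Product: 23 (3R,4aR,5S,9aS)-5-hydroxy-2,5,9,9-tetramethyl-4,4a,5,6,7,8,9,9a-octahydro-3H-benzo[7]annulen-3-yl 3-[(tert-butyldimethylsilyl)oxy]-4-methoxybenzoate
Conditions: PPh3, DIAD, THF, 0 °C → rt
Reagents that add atoms: none
Why: Mitsunobu esterification: the alkoxyphosphonium ion of the secondary allylic alcohol is displaced by the carboxylate with inversion, turning (4S) into (4R). The tertiary C7 hydroxyl cannot be displaced and the masked phenol cannot compete.

Step 13
Reactants: 23 (3R,4aR,5S,9aS)-5-hydroxy-2,5,9,9-tetramethyl-4,4a,5,6,7,8,9,9a-octahydro-3H-benzo[7]annulen-3-yl 3-[(tert-butyldimethylsilyl)oxy]-4-methoxybenzoate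
Product: 24 (3R,4aR,5S,9aS)-5-hydroxy-2,5,9,9-tetramethyl-4,4a,5,6,7,8,9,9a-octahydro-3H-benzo[7]annulen-3-yl 3-hydroxy-4-methoxybenzoate
Conditions: TBAF, AcOH, THF, 0 °C
Reagents that add atoms: none
Why: Fluoride cleavage of the aryl silyl ether; acetic acid buffers the phenoxide so that the allylic benzoate is not attacked.

## Compound list

1 | 2-methylbut-3-en-2-ol | CC(C)(O)C=C | starting material
2 | triethyl orthoacetate | CCOC(C)(OCC)OCC | starting material
3 | 1-ethoxy-1-[(2-methylbut-3-en-2-yl)oxy]ethene (mixed ketene acetal) | C=C(OCC)OC(C)(C)C=C | intermediate (not isolated)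
4 | ethyl 5-methylhex-4-enoate | CCOC(=O)CCC=C(C)C | intermediate
5 | 5-methylhex-4-enoic acid | CC(C)=CCCC(=O)O | intermediate
6 | 2-methylanisole | COc1ccccc1C | starting material
7 | 5-(4-methoxy-3-methylphenyl)-5-methylhexanoic acid | COc1ccc(cc1C)C(C)(C)CCCC(=O)O | intermediate (not isolated)
8 | 3-methoxy-2,9,9-trimethyl-6,7,8,9-tetrahydro-5H-benzo[7]annulen-5-one | COc1cc2c(cc1C)C(C)(C)CCCC2=O | intermediate
9 | (5R)-3-methoxy-2,9,9-trimethyl-6,7,8,9-tetrahydro-5H-benzo[7]annulen-5-ol | COc1cc2c(cc1C)C(C)(C)CCC[C@H]2O | intermediate
10 | (5R)-3-methoxy-2,9,9-trimethyl-4,5,6,7,8,9-hexahydro-1H-benzo[7]annulen-5-ol (enol ether C3=C4, alkene C1=C6) | COC1=C(C)CC2=C(C1)[C@H](O)CCCC2(C)C | intermediate (not isolated)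
11 | (5'R)-2',9',9'-trimethyl-1',2',4',5',6',7',8',9'-octahydrospiro[1,3-dioxolane-2,3'-benzo[7]annulen]-5'-ol, both C2' epimers (C4 ketal, C1=C6 alkene, C7 carbinol) | CC1CC2=C(CC13OCCO3)[C@H](O)CCCC2(C)C | intermediate
12 | (4a'R,5'R,9a'S)-2',9',9'-trimethyldecahydrospiro[1,3-dioxolane-2,3'-benzo[7]annulen]-5'-ol, both C2' epimers (cis fusion, H1 and H6 syn to the C7 hydroxyl) | CC1C[C@H]2[C@@H](CC13OCCO3)[C@H](O)CCCC2(C)C | intermediate
13 | (4a'R,9a'S)-2',9',9'-trimethyloctahydrospiro[1,3-dioxolane-2,3'-benzo[7]annulen]-5'(1'H)-one, both C2' epimers | CC1C[C@H]2[C@@H](CC13OCCO3)C(=O)CCCC2(C)C | intermediate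
14 | (4a'R,5'S,9a'S)-2',5',9',9'-tetramethyldecahydrospiro[1,3-dioxolane-2,3'-benzo[7]annulen]-5'-ol, both C2' epimers | CC1C[C@H]2[C@@H](CC13OCCO3)[C@@](C)(O)CCCC2(C)C | intermediate (not isolated)
15 | (4aR,5S,9aS)-5-hydroxy-2,5,9,9-tetramethyldecahydro-3H-benzo[7]annulen-3-one, both C2 epimers | CC1C[C@H]2[C@@H](CC1=O)[C@@](C)(O)CCCC2(C)C | intermediate
16 | (4aR,5S,9aS)-2,5,9,9-tetramethyl-3,5-bis(trimethylsilyloxy)-4,4a,5,6,7,8,9,9a-octahydro-1H-benzo[7]annulene | CC1=C(O[Si](C)(C)C)C[C@@H]2[C@H](C1)C(C)(C)CCC[C@]2(C)O[Si](C)(C)C | intermediate (not isolated)
17 | (4aR,5S,9aS)-2,5,9,9-tetramethyl-5-(trimethylsilyloxy)-4,4a,5,6,7,8,9,9a-octahydro-3H-benzo[7]annulen-3-one | O=C1C[C@@H]2[C@H](C=C1C)C(C)(C)CCC[C@]2(C)O[Si](C)(C)C | intermediate (not isolated)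
18 | (4aR,5S,9aS)-5-hydroxy-2,5,9,9-tetramethyl-4,4a,5,6,7,8,9,9a-octahydro-3H-benzo[7]annulen-3-one | O=C1C[C@@H]2[C@H](C=C1C)C(C)(C)CCC[C@]2(C)O | intermediate
19 | (3S,4aR,5S,9aS)-2,5,9,9-tetramethyl-4,4a,5,6,7,8,9,9a-octahydro-3H-benzo[7]annulene-3,5-diol | O[C@H]1C[C@@H]2[C@H](C=C1C)C(C)(C)CCC[C@]2(C)O | intermediate
20 | 3-hydroxy-4-methoxybenzoic acid (isovanillic acid) | COc1ccc(C(=O)O)cc1O | starting material
21 | tert-butyldimethylsilyl 3-[(tert-butyldimethylsilyl)oxy]-4-methoxybenzoate | COc1ccc(C(=O)O[Si](C)(C)C(C)(C)C)cc1O[Si](C)(C)C(C)(C)C | intermediate (not isolated)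
22 | 3-[(tert-butyldimethylsilyl)oxy]-4-methoxybenzoic acid | COc1ccc(C(=O)O)cc1O[Si](C)(C)C(C)(C)C | intermediate
23 | (3R,4aR,5S,9aS)-5-hydroxy-2,5,9,9-tetramethyl-4,4a,5,6,7,8,9,9a-octahydro-3H-benzo[7]annulen-3-yl 3-[(tert-butyldimethylsilyl)oxy]-4-methoxybenzoate | COc1ccc(C(=O)O[C@@H]2C[C@@H]3[C@H](C=C2C)C(C)(C)CCC[C@]3(C)O)cc1O[Si](C)(C)C(C)(C)C | intermediate
24 | (3R,4aR,5S,9aS)-5-hydroxy-2,5,9,9-tetramethyl-4,4a,5,6,7,8,9,9a-octahydro-3H-benzo[7]annulen-3-yl 3-hydroxy-4-methoxybenzoate | COc1ccc(C(=O)O[C@@H]2C[C@@H]3[C@H](C=C2C)C(C)(C)CCC[C@]3(C)O)cc1O | target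

## Step count and least certain steps

Total: 13 steps. Longest linear sequence: 12 steps (steps 1–10, 12, 13); step 11 is a one-step side branch.

**Step 3 (key step).** The most likely failure is acylation overtaking alkylation, which would close the ring in the reversed orientation with the carbonyl para to methoxy. Acid-promoted loss or migration of the tertiary alkyl group during the warm stage and double alkylation of 6 are further risks. All are ordinary Friedel–Crafts events, and the ring closure has to occur at a carbon the methoxy group does not activate.
Fallback, setting out from 6: acylation with glutaric anhydride (AlCl3, CH2Cl2) fixes the para bond first and should give 5-(4-methoxy-3-methylphenyl)-5-oxopentanoic acid F1. Esterification (MeOH, H2SO4) gives methyl 5-(4-methoxy-3-methylphenyl)-5-oxopentanoate F2. Geminal dimethylation of the aryl ketone with Me2TiCl2 (from Me2Zn and TiCl4, CH2Cl2, −30 → 0 °C) gives methyl 5-(4-methoxy-3-methylphenyl)-5-methylhexanoate F3. Saponification returns the route at 7, which is closed to 8 with P2O5–MeSO3H alone.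

**Step 5.** Two processes threaten this step. The first is reductive cleavage of the benzylic C–O bond whenever the alkoxide is protonated while lithium is present, together with slow reduction of the very electron-rich ring. The second is ionisation of the allylic C7 carbinol or migration of the C1=C6 alkene during the acid-catalysed exchange. The procedure itself counters the first; the fallback answers the second.
Fallback, setting out from 10: hydrolysis with oxalic acid in aqueous methanol gives (5R)-5-hydroxy-2,9,9-trimethyl-1,2,4,5,6,7,8,9-octahydro-3H-benzo[7]annulen-3-one F4. Hydroxyl-directed hydrogenation with [Ir(cod)(PCy3)(py)]PF6 gives (4aR,5R,9aS)-5-hydroxy-2,9,9-trimethyldecahydro-3H-benzo[7]annulen-3-one F5. Only then is the ketone ketalised (ethane-1,2-diol, PPTS, benzene, water removal), on a compound with no allylic carbinol, to rejoin the route at 12. If C–O cleavage in the metal reduction cannot be suppressed, the sequence given under step 6 avoids the dissolving metal altogether.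

**Step 6.** The most likely failure is lack of turnover. The alkene lies between the quaternary C11 and the substituted C7, and even with hydroxyl binding it may not reach the iridium centre before the catalyst collapses to inactive hydride clusters. Acidic iridium hydrides may also open the ketal.
Fallback, setting out from 9: the tetrasubstituted alkene is never formed. Demethylation (NaSEt, DMF, 130 °C) gives (5R)-2,9,9-trimethyl-6,7,8,9-tetrahydro-5H-benzo[7]annulene-3,5-diol F6. Hydrogenation of the phenol ring over Rh/Al2O3 (H2 50 bar, i-PrOH) should add all hydrogens to one face, that of the benzylic hydroxyl that anchors the ring to the metal, giving (2R,3S,4aR,5R,9aS)-2,9,9-trimethyldecahydro-1H-benzo[7]annulene-3,5-diol F7. Oxidation of both secondary alcohols (n-Pr4N[RuO4], NMO) gives (4aR,9aS)-2,9,9-trimethyloctahydro-1H-benzo[7]annulene-3,5-dione F8. Ketalisation of the less hindered six-membered-ring carbonyl (ethane-1,2-diol, PPTS) rejoins the route at 13. If hydrogen instead entered from the face opposite to the hydroxyl, the (S)-carbinol from the enantiomeric catalyst of step 4 would be used, since the carbinol centre is erased in 13.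

**Step 8.** The most likely failure is low or reversed facial selectivity, because ring B is flexible and the argument rests on one neighbouring centre. Enolisation with epimerisation of C6 is the second risk.
Fallback, setting out from 13: oxygen rather than carbon is brought in from the accessible face, which gives the opposite sense of induction. Wittig methylenation (Ph3P=CH2, THF) gives the exocyclic alkene (4a'R,9a'S)-2',9',9'-trimethyl-5'-methylidenedecahydrospiro[1,3-dioxolane-2,3'-benzo[7]annulene] F9. Epoxidation (dimethyldioxirane, acetone) gives the spiro-epoxide with oxygen anti to H6 F10. LiEt3BH opens it at the methylene carbon and rejoins the route at 14, which the acidic work-up takes on to 15.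

**Step 12.** The most likely failure is displacement with allylic transposition (attack at C2), elimination to the diene, or incomplete inversion, because the electron-rich acid 22 is a weak partner for the alkoxyphosphonium ion.
Fallback, setting out from 19: inversion and acylation are separated. Mitsunobu reaction with the more acidic 4-nitrobenzoic acid gives the (3R)-4-nitrobenzoate F11. Methanolysis (K2CO3, MeOH) gives (3R,4aR,5S,9aS)-2,5,9,9-tetramethyl-4,4a,5,6,7,8,9,9a-octahydro-3H-benzo[7]annulene-3,5-diol F12. Acylation of the secondary hydroxyl with 22 under carbodiimide activation (EDC·HCl, DMAP, CH2Cl2), with retention, rejoins the route at 23.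

## Further compounds

F1 | step 3 | 5-(4-methoxy-3-methylphenyl)-5-oxopentanoic acid | COc1ccc(cc1C)C(=O)CCCC(=O)O
F2 | step 3 | methyl 5-(4-methoxy-3-methylphenyl)-5-oxopentanoate | COC(=O)CCCC(=O)c1ccc(OC)c(C)c1
F3 | step 3 | methyl 5-(4-methoxy-3-methylphenyl)-5-methylhexanoate | COC(=O)CCCC(C)(C)c1ccc(OC)c(C)c1
F4 | step 5 | (5R)-5-hydroxy-2,9,9-trimethyl-1,2,4,5,6,7,8,9-octahydro-3H-benzo[7]annulen-3-one (both C2 epimers) | CC1CC2=C(CC1=O)[C@H](O)CCCC2(C)C
F5 | step 5 | (4aR,5R,9aS)-5-hydroxy-2,9,9-trimethyldecahydro-3H-benzo[7]annulen-3-one (both C2 epimers) | CC1C[C@H]2[C@@H](CC1=O)[C@H](O)CCCC2(C)C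
F6 | step 6 | (5R)-2,9,9-trimethyl-6,7,8,9-tetrahydro-5H-benzo[7]annulene-3,5-diol | Oc1cc2c(cc1C)C(C)(C)CCC[C@H]2O
F7 | step 6 | (2R,3S,4aR,5R,9aS)-2,9,9-trimethyldecahydro-1H-benzo[7]annulene-3,5-diol | O[C@H]1C[C@@H]2[C@H](C[C@H]1C)C(C)(C)CCC[C@H]2O
F8 | step 6 | (4aR,9aS)-2,9,9-trimethyloctahydro-1H-benzo[7]annulene-3,5-dione | O=C1C[C@@H]2[C@H](CC1C)C(C)(C)CCCC2=O
F9 | step 8 | (4a'R,9a'S)-2',9',9'-trimethyl-5'-methylidenedecahydrospiro[1,3-dioxolane-2,3'-benzo[7]annulene] (both C2' epimers) | CC1C[C@H]2[C@@H](CC13OCCO3)C(=C)CCCC2(C)C
F10 | step 8 | C7 spiro-epoxide of F9, (5'S), epoxide oxygen anti to H6 (both C2' epimers) | CC1C[C@H]2[C@@H](CC13OCCO3)[C@]4(CO4)CCCC2(C)C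
F11 | step 12 | (3R,4aR,5S,9aS)-5-hydroxy-2,5,9,9-tetramethyl-4,4a,5,6,7,8,9,9a-octahydro-3H-benzo[7]annulen-3-yl 4-nitrobenzoate | O=C(O[C@@H]1C[C@@H]2[C@H](C=C1C)C(C)(C)CCC[C@]2(C)O)c1ccc(cc1)[N+](=O)[O-]
F12 | step 12 | (3R,4aR,5S,9aS)-2,5,9,9-tetramethyl-4,4a,5,6,7,8,9,9a-octahydro-3H-benzo[7]annulene-3,5-diol | O[C@@H]1C[C@@H]2[C@H](C=C1C)C(C)(C)CCC[C@]2(C)O
A1 | alternative 1 | 3-bromo-3-methylbutan-2-one | CC(=O)C(C)(C)Br
A2 | alternative 1 | 2-methylfuran | Cc1ccco1
A3 | alternative 1 | (1R,5R)-1,4,4-trimethyl-8-oxabicyclo[3.2.1]oct-6-en-3-one | C[C@@]12C=C[C@@H](O1)C(C)(C)C(=O)C2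
A4 | alternative 2 | (8E,10E)-11-[(tert-butyldimethylsilyl)oxy]-7,7,10-trimethylundeca-1,8,10-trien-3-one | C=CC(=O)CCCC(C)(C)/C=C/C(C)=C/O[Si](C)(C)C(C)(C)C
A5 | alternative 2 | (3S,4aR,9aS)-3-[(tert-butyldimethylsilyl)oxy]-2,9,9-trimethyl-3,4,4a,6,7,8,9,9a-octahydro-5H-benzo[7]annulen-5-one | CC(C)(C)[Si](C)(C)O[C@H]1C[C@@H]2[C@H](C=C1C)C(C)(C)CCCC2=O
A6 | alternative 3 | endo-chloro(methyl)cyclopropane fused at C2–C4 to the five-membered ring of the cis-hydroazulene C7 triethylsilyl ether | C[C@@]1(Cl)[C@@H]2C[C@@H]3[C@H]([C@H]12)C(C)(C)CCC[C@]3(C)O[Si](CC)(CC)CC
A7 | alternative 3 | bis-silyl ether of the target (C7 triethylsilyl ether, aryl tert-butyldimethylsilyl ether) | COc1ccc(C(=O)O[C@@H]2C[C@@H]3[C@H](C=C2C)C(C)(C)CCC[C@]3(C)O[Si](CC)(CC)CC)cc1O[Si](C)(C)C(C)(C)C
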